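## Remarks on the chemistry (assumptions)

- Ethyl 2-acetyl-3-methylbutanoate (12) and 2-chloro-1,1-dimethoxyethane (18) are taken as catalogue compounds; 12 is otherwise one alkylation away from ethyl acetoacetate and 2-iodopropane.
- The alkoxy ynone cannot coexist with enolates, amines or a free vinylogous acid, so the pyrone is completed first and the ynone is made in the step directly before the cycloaddition.
- The C12 oxygen is carried as a benzyl ether rather than a methyl ether. This changes a protecting group only: the carbon skeleton and the two bonds formed in the cycloaddition are unchanged. It removes the need to hydrolyse a methoxyquinone next to a methyl ester.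
- Configurations were checked along the route: C10 and C5 are both (S) in 6, 20, 22 and 24, although the locants change with the parent chain.
- In step 1 the enantiomer of the ligand is chosen by a short screen so that the isopropenyl group enters the face that gives (S) at C5.

## Structural features

The target is a ring-A-opened abietane. A cyclohexanone ring B (C5, C6, C7, C8, C9, C10) is fused along C8–C9 to a fully substituted 2-hydroxy-1,4-benzoquinone ring C (C8, C9, C11, C12, C13, C14). The locants used throughout are: C10 the quaternary carbon (methyl and CH2CH2CO2Me), C5 the isopropenyl methine, C6 the methylene, C7 the ring ketone, C8 (on C7) and C9 (on C10) the shared carbons, C11 the quinone carbonyl next to C9, C12 the C–OH, C13 the C–isopropyl and C14 the quinone carbonyl next to C8. The only stereocentres, C10 (S, quaternary) and C5 (S), are adjacent, with methyl and isopropenyl cis; neither is enolisable once set. Fragile groups are the hydroxyquinone (base, nucleophiles, reductants), the isopropenyl group (protic acid, carbocations, hydrogenation, electrophilic oxidants) and the methyl ester (hydroxide, hard nucleophiles). The real difficulty is ring C: six substituents, three of them oxygen, in a fixed order, wedged between the C7 ketone and the quaternary C10, so stepwise substitution of a preformed arene would fight both sterics and regiochemistry. The key step uses the fact that ring C shares C8–C9 with ring B and that C8 is the α-carbon of the C7 ketone. A 2-pyrone attached to C10 through C9 and an ynone whose carbonyl is C7 can therefore be joined at C8–C9 and C13–C14 in one cycloaddition, and loss of CO2 leaves ring C fully substituted.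

## Logic of the disconnections

24 to 23: the C11–O bond is removed. The hydroxyquinone is the most sensitive part of 24, so it is revealed last from a benzene ring in which C11 is the only unsubstituted position. The gain is that ring C travels as a robust arene. The forward step needs an oxidant that attacks an electron-rich phenol and leaves the alkene, the C6 methylene and the ester alone.

23 to 22: the O12–benzyl and O14–methyl bonds are cut. Both oxygens must be capped during the cycloaddition, because a free vinylogous acid would add to the ynone. The two caps are chosen so that one sulfide-buffered boron Lewis acid removes both, the benzyl group by displacement at the benzylic carbon and the methyl group through chelation to the C7 ketone. The gain is one deprotection step and no hydrolysis beside the ester. The demand is that no free carbocation or strong protic acid forms near the isopropenyl group.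

22 to 20 (through 21): C8–C9 and C13–C14 are cut, which opens rings B and C together. The cut is made here because it turns a hexasubstituted arene into an acyclic chain whose substituent order is fixed by a tether. The gain is two rings and every ring-C substituent in one step. The demand is that the cycloaddition outruns ene and polymerisation pathways of the ynone.

20 to 17 and 18 (through 19): C7–C8 is cut. The alkoxy ynone is the most fragile function in the route, so it is introduced immediately before it is consumed. The gain is that all earlier steps handle only an amide. The demand is mono-addition at the amide carbonyl in the presence of a methyl ester and a lactone, and release of the ynone in an acidic, amine-free medium.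

17 to 15 (through 16): the lactone O–C(=O) bond of the pyrone and the O12–benzyl bond are cut. This reduces the heterocycle to an open 3,5-dioxo ester that already holds C9, C11, C12, C13 and the isopropyl group. The demand is that the enol oxygen at C9 closes onto the ethyl ester faster than carbon acylation by the other ester or the amide.

15 to 11 and 12 (through 13 and 14): C9–C11 is cut. This joins the chiral half to a five-carbon achiral piece that carries the isopropyl group. The demand is that a carbon nucleophile picks the hindered but highly activated C9 acyl group over the amide and the methyl ester.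

11 to 9 (through 10): the C7–N bond is cut. The two carboxyl groups of 9 differ sharply in hindrance, so a cyclic anhydride is opened at the unhindered C7 carbonyl. The gain is differentiation without protecting groups. The demand is regioselective aminolysis.

9 to 8 to 7 to 6: in the retrosynthetic sense C9 and C7 are joined into a five-membered ring ketone. The ring lets both stereocentres be set on a rigid template, and its carbonyl and α'-methylene become C9 and C7. The demand is oxidation at the only enolisable position followed by clean C–C cleavage that spares the alkene.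

6 to 1, 2 and 3 (through 4 and 5): the C5–isopropenyl bond and the C10–CH2 bond are cut. This leaves an achiral enone and two simple three-carbon pieces. The demand is face-selective conjugate addition and trapping of the resulting enolate on the face away from the new substituent.

## Other disconnections considered

Alternative 1: The cut removes the C5–isopropenyl bond and the bond from C10 to the first chain carbon, leaving naphthalene A1 with a chiral oxazoline on the future C10. In the forward step isopropenyllithium A2 would add at C5 next to the oxazoline, and the aza-enolate would be alkylated at C10 by iodide A3 on the opposite face to give dihydronaphthalene A4.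
- In favour: both stereocentres arise in one flask with the trans nucleophile/electrophile relationship the target needs, under a stoichiometric auxiliary whose sense of induction is well understood. Rings B and C and the three ring-C oxygens are present from the start.
- Against: the oxazoline carbon must be reduced to a methyl group at a neopentyl position, the silyl ether chain oxidised to the ester, the enol ether hydrolysed, and A1 itself needs a multistep synthesis. The ring that must accept the organolithium carries a donor methoxy group.
- Comparison: on stereocontrol this route is the equal of the chosen plan and probably the better, since the chosen plan rests on a catalytic step whose selectivity for an alkenyl Grignard reagent must be established. On mechanistic risk the two are comparable. On step economy it is clearly longer, because most functional-group work comes after the key step.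

Alternative 2: The cut crosses ring B at C9–C10 and C5–C6. Dienal A5 would react through its α,β-double bond with silyloxydiene A6 under a chiral boron Lewis acid to give cyclohexene A7.
- In favour: it is catalytic, both stereocentres form in one event from cheap achiral partners, and the cis methyl/isopropenyl relationship follows directly from the (E)-geometry of A5. On this point it is better than the chosen plan, which needs ligand control and substrate control in sequence.
- Against: A5 is a trisubstituted dienophile that is also a diene, so low rate and self-reaction are likely. After A7 the whole of ring C (six carbons, three oxygens, the isopropyl group), the C7 ketone and a two-carbon homologation of the aldehyde are still missing.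
- Comparison: structurally it solves the easier half and leaves the hexasubstituted ring open. Mechanistically the key step is well understood. In step count it would be the longest of the four.

Alternative 3: The cut is C8–C14, preceded by C9–C11. Alkenyllithium A9 would add to dione A8 at the carbonyl next to the isopropoxy carbon to give cyclobutenone A10. Heating would open the four-membered ring to a dienylketene that closes onto C8, giving hydroquinone A11.
- In favour: the electrocyclic cascade is dependable for fully substituted rings, the substituent order of ring C is fixed by A8, and all three ring-C oxygens arrive at the right level, C11 included. Oxidation to the quinone is then trivial and no late C–H oxidation is needed, which is an advantage over the chosen plan.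
- Against: only ring C is made. Ring B with both stereocentres must already exist as an enantiopure, hindered alkenyl metal next to the quaternary carbon. A ketal, a silyl ether and an isopropyl ether must be removed or adjusted afterwards, the last with a Lewis acid near the isopropenyl group.
- Comparison: in predictability of the key step it is equal or better. In convergence it is weaker (one ring instead of two). In step count it is longer.

Key step: step 9

## Route

Step 1
Reactants: 1 2-bromopropene; 2 2-methylcyclopent-2-en-1-one; 3 methyl acrylate
Product: 6 methyl 3-[(1S,5S)-1-methyl-2-oxo-5-(prop-1-en-2-yl)cyclopentyl]propanoate, via isopropenylmagnesium bromide 4 (not isolated), via magnesium enolate 5 (not isolated)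
Conditions: 1, Mg, 2-MeTHF, 40 °C; then 2, Cu(OTf)2 (5 mol %), chiral C2-symmetric imidazolinium salt (NHC precursor, 6 mol %), Et2O, −30 °C; then 3 (1.2 equiv), −78 → −30 °C; aq. NH4Cl
Reagents that add atoms: none
Why: Copper-catalysed asymmetric conjugate addition of a Grignard reagent to an α-substituted cyclic enone, with Michael trapping of the regiodefined magnesium enolate; the ligand sets C5 (S) and the acrylate then enters the enolate face anti to the new isopropenyl group, which places methyl and isopropenyl cis at C10 (S).

Step 2
Reactants: 6 methyl 3-[(1S,5S)-1-methyl-2-oxo-5-(prop-1-en-2-yl)cyclopentyl]propanoate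
Product: 7 methyl 3-[(1S,5S)-3-hydroxy-1-methyl-2-oxo-5-(prop-1-en-2-yl)cyclopentyl]propanoate (both epimers at the carbinol carbon)
Conditions: KN(SiMe3)2, THF, −78 °C; 2-(phenylsulfonyl)-3-phenyloxaziridine, −78 °C; aq. NH4Cl
Reagents that add atoms: 2-(phenylsulfonyl)-3-phenyloxaziridine, O=S(=O)(c1ccccc1)N1OC1c1ccccc1
Why: Enolate hydroxylation with an N-sulfonyloxaziridine; the ketone has a single enolisable position (C7), the ketone is deprotonated ahead of the ester at −78 °C, and the enolate oxygen-transfer does not touch the alkene; the new carbinol centre is uncontrolled and is destroyed in step 3.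

Step 3
Reactants: 7 methyl 3-[(1S,5S)-3-hydroxy-1-methyl-2-oxo-5-(prop-1-en-2-yl)cyclopentyl]propanoate
Product: 8 (2S,3S)-2-(3-methoxy-3-oxopropyl)-2-methyl-5-oxo-3-(prop-1-en-2-yl)pentanoic acid (may sit partly as its cyclic lactol)
Conditions: NaIO4, THF/H2O, 0 °C → rt
Reagents that add atoms: water, O
Why: Malaprade-type periodate cleavage of an α-hydroxy ketone through its hydrate gives the C9 acid and the C7 aldehyde; periodate does not attack an isolated alkene, and a ketol shift before cleavage would not matter because both isomers converge in step 4.

Step 4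
Reactants: 8 (2S,3S)-2-(3-methoxy-3-oxopropyl)-2-methyl-5-oxo-3-(prop-1-en-2-yl)pentanoic acid
Product: 9 (2S,3S)-2-(3-methoxy-3-oxopropyl)-2-methyl-3-(prop-1-en-2-yl)pentanedioic acid
Conditions: NaClO2, NaH2PO4, 2-methylbut-2-ene, t-BuOH/H2O, 0 °C → rt
Reagents that add atoms: sodium chlorite, [Na+].[O-]Cl=O
Why: Pinnick oxidation of the aldehyde (reached through the open form of the lactol); the excess of 2-methylbut-2-ene removes hypochlorous acid before it can reach the isopropenyl group.

Step 5
Reactants: 9 (2S,3S)-2-(3-methoxy-3-oxopropyl)-2-methyl-3-(prop-1-en-2-yl)pentanedioic acid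
Product: 11 (2S,3S)-5-[methoxy(methyl)amino]-2-(3-methoxy-3-oxopropyl)-2-methyl-5-oxo-3-(prop-1-en-2-yl)pentanoic acid, via cyclic anhydride 10 (not isolated)
Conditions: DCC, CH2Cl2, 0 °C → rt; then MeNH(OMe)·HCl, Et3N, 0 °C → rt
Reagents that add atoms: N,O-dimethylhydroxylamine hydrochloride, CNOC.Cl
Why: Carbodiimide dehydration closes the six-membered anhydride, and aminolysis then takes place at the carbonyl flanked by CH2 (C7) and not at the one on the quaternary carbon (C9), a sterically controlled anhydride opening that differentiates the two acids without protecting groups.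

Step 6
Reactants: 11 (2S,3S)-5-[methoxy(methyl)amino]-2-(3-methoxy-3-oxopropyl)-2-methyl-5-oxo-3-(prop-1-en-2-yl)pentanoic acid; 12 ethyl 2-acetyl-3-methylbutanoate
Product: 15 methyl (4S,5S)-4-[4-(ethoxycarbonyl)-5-methyl-3-oxohexanoyl]-7-[methoxy(methyl)amino]-4-methyl-7-oxo-5-(prop-1-en-2-yl)heptanoate, via acid chloride 13 (not isolated), via dilithium dienolate 14 (not isolated)
Conditions: 11, 1-chloro-N,N,2-trimethylprop-1-en-1-amine, CH2Cl2, 0 °C → rt, concentrate; 12 (3 equiv), LiN(i-Pr)2 (6.2 equiv), THF, −78 → 0 → −78 °C; add 13, −78 °C, 30 min; AcOH, −78 °C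
Reagents that add atoms: none
Why: The α-chloroenamine makes the acid chloride without liberating HCl, and the acid chloride has no α-hydrogen, so no ketene can form; Claisen-type γ-C-acylation of the β-keto ester dianion is fast at −78 °C, where the amide and the methyl ester react far more slowly, and excess dianion deprotonates the product and prevents a second acylation.

Step 7
Reactants: 15 methyl (4S,5S)-4-[4-(ethoxycarbonyl)-5-methyl-3-oxohexanoyl]-7-[methoxy(methyl)amino]-4-methyl-7-oxo-5-(prop-1-en-2-yl)heptanoate
Product: 17 methyl (4S,5S)-4-[4-(benzyloxy)-2-oxo-3-(propan-2-yl)-2H-pyran-6-yl]-7-[methoxy(methyl)amino]-4-methyl-7-oxo-5-(prop-1-en-2-yl)heptanoate, via hydroxypyrone 16 (not isolated)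
Conditions: DBU (1.1 equiv), MeCN, 70 °C; then BnBr (1.2 equiv), 60 °C
Reagents that add atoms: benzyl bromide, BrCc1ccccc1
Why: Base-mediated lactonisation of a 3,5-dioxo ester (the C9 enolate oxygen closes a six-membered ring onto the ethyl ester) gives the 4-hydroxy-2-pyrone as its amidinium salt, which undergoes Williamson O-benzylation at the 4-oxygen; C3 is blocked by the isopropyl group, and carbon acylation of a diketone enolate by an unactivated ester or amide needs much stronger activation than an amidine base.

Step 8
Reactants: 17 methyl (4S,5S)-4-[4-(benzyloxy)-2-oxo-3-(propan-2-yl)-2H-pyran-6-yl]-7-[methoxy(methyl)amino]-4-methyl-7-oxo-5-(prop-1-en-2-yl)heptanoate; 18 2-chloro-1,1-dimethoxyethane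
Product: 20 methyl (4S,5S)-4-[4-(benzyloxy)-2-oxo-3-(propan-2-yl)-2H-pyran-6-yl]-9-methoxy-4-methyl-7-oxo-5-(prop-1-en-2-yl)non-8-ynoate, via lithium methoxyacetylide 19 (not isolated)
Conditions: 18, Et2NH, n-BuLi (3.0 equiv), THF, 0 °C; cannulate 19 (1.5 equiv) into 17, THF, −78 °C; AcOH/THF, −78 °C; cold aq. citric acid
Reagents that add atoms: none
Why: Double elimination of the chloroacetal gives the alkynide, which adds once to the N-methoxy-N-methylamide (Weinreb ketone synthesis) because the chelated tetrahedral intermediate survives until quench; quenching with acid at −78 °C protonates every amine before the ynone is released, and a methoxy rather than a higher alkoxy group is used because it has no β-hydrogen for later thermal retro-ene loss.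

Step 9
Reactants: 20 methyl (4S,5S)-4-[4-(benzyloxy)-2-oxo-3-(propan-2-yl)-2H-pyran-6-yl]-9-methoxy-4-methyl-7-oxo-5-(prop-1-en-2-yl)non-8-ynoate
Product: 22 methyl 3-[(1S,2S)-7-(benzyloxy)-5-methoxy-1-methyl-4-oxo-6-(propan-2-yl)-2-(prop-1-en-2-yl)-1,2,3,4-tetrahydronaphthalen-1-yl]propanoate, via bridged lactone 21 (not isolated)
Conditions: PhMe (0.01 M), BHT (5 mol %), 110 → 130 °C, sealed tube
Reagents that add atoms: none
Why: The pyrone diene (C9=C11–C12=C13) and the ynone (C8≡C14) undergo a thermal intramolecular [4+2] cycloaddition to the 2-oxabicyclo[2.2.2]octadienone 21, which loses CO2 by retro-[4+2] at the same temperature to give the benzene ring. The closest known reaction type is the intramolecular 2-pyrone–alkyne Diels–Alder benzannulation with extrusion of CO2. Ring B, six-membered, closes by formation of C8–C9 in the fused mode through the four-atom tether C10–C5–C6–C7, exo with respect to both π-systems. Ring C closes by the second bond, C13–C14, of the same cycloaddition and becomes aromatic by the cycloreversion. No stereocentre is created: the bridgeheads of 21 vanish with CO2, and C5 and C10 are untouched because neither is enolisable. Polarity is matched, since the nucleophilic pyrone carbon C13 (β to the benzyloxy group) meets the electrophilic β-carbon C14 of the ynone. The step needs regiocontrol, which the tether enforces, and it needs to be faster than the ene reaction of the isopropenyl group and than ynone oligomerisation; the gem-disubstituted C10, high dilution and a radical inhibitor are there to secure that.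

Step 10
Reactants: 22 methyl 3-[(1S,2S)-7-(benzyloxy)-5-methoxy-1-methyl-4-oxo-6-(propan-2-yl)-2-(prop-1-en-2-yl)-1,2,3,4-tetrahydronaphthalen-1-yl]propanoate
Product: 23 methyl 3-[(1S,2S)-5,7-dihydroxy-1-methyl-4-oxo-6-(propan-2-yl)-2-(prop-1-en-2-yl)-1,2,3,4-tetrahydronaphthalen-1-yl]propanoate
Conditions: BCl3·SMe2 (6 equiv), CH2Cl2, 0 °C → rt; aq. NaHCO3
Reagents that add atoms: none
Why: Lewis-acid ether cleavage in which dimethyl sulfide displaces the benzyl group and the methyl group from the boron-activated oxygens (the methoxy group is activated through a six-membered chelate with the C7 ketone), so no free carbocation and no protic acid is formed before the basic quench; the unchelated methyl ester is not cleaved under these conditions.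

Step 11
Reactants: 23 methyl 3-[(1S,2S)-5,7-dihydroxy-1-methyl-4-oxo-6-(propan-2-yl)-2-(prop-1-en-2-yl)-1,2,3,4-tetrahydronaphthalen-1-yl]propanoate
Product: 24 methyl 3-[(1S,2S)-7-hydroxy-1-methyl-4,5,8-trioxo-6-(propan-2-yl)-2-(prop-1-en-2-yl)-1,2,3,4,5,8-hexahydronaphthalen-1-yl]propanoate
Conditions: (KSO3)2NO (2.5 equiv), KH2PO4, acetone/H2O, 0 °C → rt
Reagents that add atoms: potassium nitrosodisulfonate, [K+].[K+].[O]N(S(=O)(=O)[O-])S(=O)(=O)[O-]
Why: Teuber oxidation of a resorcinol to a 2-hydroxy-1,4-benzoquinone: the phenoxyl radical is trapped at C11, the only free ring position, which is para to the C14 hydroxyl and ortho to the C12 hydroxyl, so both possible pathways converge on the same hydroxyquinone; the buffered radical oxidant leaves the alkene and ester untouched.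

## Compound list

1 | 2-bromopropene | C=C(C)Br | starting material
2 | 2-methylcyclopent-2-en-1-one | CC1=CCCC1=O | starting material
3 | methyl acrylate | C=CC(=O)OC | starting material
4 | isopropenylmagnesium bromide (formed in situ) | C=C(C)[Mg]Br | intermediate
5 | bromomagnesium (3S)-2-methyl-3-(prop-1-en-2-yl)cyclopent-1-en-1-olate (formed in situ) | C=C(C)[C@@H]1CCC(O[Mg]Br)=C1C | intermediate
6 | methyl 3-[(1S,5S)-1-methyl-2-oxo-5-(prop-1-en-2-yl)cyclopentyl]propanoate | C=C(C)[C@@H]1CCC(=O)[C@@]1(C)CCC(=O)OC | intermediate
7 | methyl 3-[(1S,5S)-3-hydroxy-1-methyl-2-oxo-5-(prop-1-en-2-yl)cyclopentyl]propanoate (both epimers at the carbinol carbon) | C=C(C)[C@@H]1CC(O)C(=O)[C@@]1(C)CCC(=O)OC | intermediate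
8 | (2S,3S)-2-(3-methoxy-3-oxopropyl)-2-methyl-5-oxo-3-(prop-1-en-2-yl)pentanoic acid | C=C(C)[C@H](CC=O)[C@](C)(CCC(=O)OC)C(=O)O | intermediate
9 | (2S,3S)-2-(3-methoxy-3-oxopropyl)-2-methyl-3-(prop-1-en-2-yl)pentanedioic acid | C=C(C)[C@H](CC(=O)O)[C@](C)(CCC(=O)OC)C(=O)O | intermediate
10 | methyl 3-[(3S,4S)-3-methyl-2,6-dioxo-4-(prop-1-en-2-yl)oxan-3-yl]propanoate (formed in situ) | C=C(C)[C@@H]1CC(=O)OC(=O)[C@@]1(C)CCC(=O)OC | intermediate
11 | (2S,3S)-5-[methoxy(methyl)amino]-2-(3-methoxy-3-oxopropyl)-2-methyl-5-oxo-3-(prop-1-en-2-yl)pentanoic acid | C=C(C)[C@H](CC(=O)N(C)OC)[C@](C)(CCC(=O)OC)C(=O)O | intermediate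
12 | ethyl 2-acetyl-3-methylbutanoate | CCOC(=O)C(C(C)C)C(C)=O | starting material
13 | methyl (4S,5S)-4-(carbonochloridoyl)-7-[methoxy(methyl)amino]-4-methyl-7-oxo-5-(prop-1-en-2-yl)heptanoate (formed in situ) | C=C(C)[C@H](CC(=O)N(C)OC)[C@](C)(CCC(=O)OC)C(=O)Cl | intermediate
14 | dilithium 1-ethoxy-2-(propan-2-yl)buta-1,3-diene-1,3-bis(olate) (formed in situ) | [Li]OC(=C)C(C(C)C)=C(O[Li])OCC | intermediate
15 | methyl (4S,5S)-4-[4-(ethoxycarbonyl)-5-methyl-3-oxohexanoyl]-7-[methoxy(methyl)amino]-4-methyl-7-oxo-5-(prop-1-en-2-yl)heptanoate (epimers at the isopropyl-bearing carbon, largely enolised) | C=C(C)[C@H](CC(=O)N(C)OC)[C@](C)(CCC(=O)OC)C(=O)CC(=O)C(C(C)C)C(=O)OCC | intermediate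
16 | methyl (4S,5S)-4-[4-hydroxy-2-oxo-3-(propan-2-yl)-2H-pyran-6-yl]-7-[methoxy(methyl)amino]-4-methyl-7-oxo-5-(prop-1-en-2-yl)heptanoate (formed in situ as its amidinium salt) | C=C(C)[C@H](CC(=O)N(C)OC)[C@](C)(CCC(=O)OC)C1=CC(O)=C(C(C)C)C(=O)O1 | intermediate
17 | methyl (4S,5S)-4-[4-(benzyloxy)-2-oxo-3-(propan-2-yl)-2H-pyran-6-yl]-7-[methoxy(methyl)amino]-4-methyl-7-oxo-5-(prop-1-en-2-yl)heptanoate | C=C(C)[C@H](CC(=O)N(C)OC)[C@](C)(CCC(=O)OC)C1=CC(OCc2ccccc2)=C(C(C)C)C(=O)O1 | intermediate
18 | 2-chloro-1,1-dimethoxyethane | COC(CCl)OC | starting material
19 | lithium methoxyacetylide (formed in situ) | [Li]C#COC | intermediate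
20 | methyl (4S,5S)-4-[4-(benzyloxy)-2-oxo-3-(propan-2-yl)-2H-pyran-6-yl]-9-methoxy-4-methyl-7-oxo-5-(prop-1-en-2-yl)non-8-ynoate | C=C(C)[C@H](CC(=O)C#COC)[C@](C)(CCC(=O)OC)C1=CC(OCc2ccccc2)=C(C(C)C)C(=O)O1 | intermediate
21 | bridged lactone cycloadduct: 2-oxabicyclo[2.2.2]octa-5,7-dien-3-one with C9 and C13 as bridgeheads, joined by O–C(=O), by C11H=C12(OBn) and by C8=C14(OMe), ring B fused at C8–C9; C5 and C10 as in 20, bridgehead configuration immaterial (formed in situ) | C=C(C)[C@@H]1CC(=O)C2=C(OC)C3(C(C)C)C(=O)OC2(C=C3OCc4ccccc4)[C@@]1(C)CCC(=O)OC | intermediate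
22 | methyl 3-[(1S,2S)-7-(benzyloxy)-5-methoxy-1-methyl-4-oxo-6-(propan-2-yl)-2-(prop-1-en-2-yl)-1,2,3,4-tetrahydronaphthalen-1-yl]propanoate | C=C(C)[C@@H]1CC(=O)c2c(OC)c(C(C)C)c(OCc3ccccc3)cc2[C@@]1(C)CCC(=O)OC | intermediate
23 | methyl 3-[(1S,2S)-5,7-dihydroxy-1-methyl-4-oxo-6-(propan-2-yl)-2-(prop-1-en-2-yl)-1,2,3,4-tetrahydronaphthalen-1-yl]propanoate | C=C(C)[C@@H]1CC(=O)c2c(O)c(C(C)C)c(O)cc2[C@@]1(C)CCC(=O)OC | intermediate
24 | methyl 3-[(1S,2S)-7-hydroxy-1-methyl-4,5,8-trioxo-6-(propan-2-yl)-2-(prop-1-en-2-yl)-1,2,3,4,5,8-hexahydronaphthalen-1-yl]propanoate | C=C(C)[C@@H]1CC(=O)C2=C(C(=O)C(O)=C(C(C)C)C2=O)[C@@]1(C)CCC(=O)OC | target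

## Step count and risk

Total step count: 11. Longest linear sequence: 11 steps (from 1 and 2 to 24); 3, 12 and 18 enter as purchased compounds.

Least certain steps:

Step 9 (key step). The cycloaddition may be too slow, because the donor on the alkyne raises its acceptor orbital and the C13–C14 bond joins two fully substituted carbons; oligomerisation of the push–pull ynone or its intramolecular ene reaction with the isopropenyl group could then take over. The fallback keeps the same two ring-forming bonds but uses a donor-free dienophile and puts the C14 oxygen on afterwards. It sets out from 17: ethynylmagnesium bromide (THF, −20 °C, acid quench) gives the terminal ynone F1; NBS with catalytic AgNO3 in acetone gives the bromo ynone F2; heating in toluene gives, after loss of CO2, the aryl bromide F3 with bromine at C14; and CuI-catalysed substitution with NaOMe in MeOH/DMF, helped by the ortho ketone, returns to the route at 22.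

Step 1. The magnesium enolate may add sluggishly to the acrylate, with oligomerisation of the acrylate or proton transfer to the α'-position followed by a second addition; the face selectivity of an alkenyl Grignard reagent with this ligand class must also be established by screening. The fallback separates the two events. From 2 and 4 the copper-catalysed addition is quenched with a proton source to give the trans ketone F4, which is then treated with 3 and catalytic t-BuOK in t-BuOH; the thermodynamic enolate on the methyl-bearing carbon adds anti to the isopropenyl group, and the route is rejoined at 6.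

Step 6. The strongly basic dianion may attack the amide or the methyl ester, or the acid chloride may be intercepted by the neighbouring amide carbonyl before it is acylated. The fallback uses a neutral carbon nucleophile. From 12, silylation (Me3SiCl/Et3N, then LiN(i-Pr)2/Me3SiCl) gives the bis(silyl) dienol ether F5, which is acylated at its terminal carbon by 13 in CH2Cl2 from −78 °C to rt (Mukaiyama-type acylation without strong base); aqueous work-up returns to the route at 15.

Step 8. Amine may add to the alkoxy ynone as the tetrahedral intermediate collapses, or a second alkynide may add if the quench is not cold and acidic enough. The fallback forms the ynone by oxidation in an amine-free flask. From 17, Cp2Zr(H)Cl in THF reduces the amide to the aldehyde F6 without touching the esters; 19 is added at −78 °C to give the propargylic alcohol F7 (both epimers), which is not a conjugate acceptor; Dess–Martin oxidation buffered with NaHCO3 returns to the route at 20.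

Step 10. Protonation of the isopropenyl group by acid formed during the double dealkylation, followed by chloride capture or cyclisation onto the electron-rich ring, or incomplete cleavage of one of the two ethers, may occur. The fallback removes the two groups at different stages under milder activation. From 22, MgI2·OEt2 in toluene cleaves only the methoxy group chelated to the C7 ketone and gives the phenol F8; (KSO3)2NO oxidises it at the free para position to the benzyloxyquinone F9; and one equivalent of BCl3 at −78 °C removes the benzyl group through a chelate with the C11 carbonyl at a temperature where the alkene is inert, rejoining the route at 24.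

## Further compounds

F1 | step 9 | methyl (4S,5S)-4-[4-(benzyloxy)-2-oxo-3-(propan-2-yl)-2H-pyran-6-yl]-4-methyl-7-oxo-5-(prop-1-en-2-yl)non-8-ynoate | C=C(C)[C@H](CC(=O)C#C)[C@](C)(CCC(=O)OC)C1=CC(OCc2ccccc2)=C(C(C)C)C(=O)O1
F2 | step 9 | methyl (4S,5S)-4-[4-(benzyloxy)-2-oxo-3-(propan-2-yl)-2H-pyran-6-yl]-9-bromo-4-methyl-7-oxo-5-(prop-1-en-2-yl)non-8-ynoate | C=C(C)[C@H](CC(=O)C#CBr)[C@](C)(CCC(=O)OC)C1=CC(OCc2ccccc2)=C(C(C)C)C(=O)O1
F3 | step 9 | methyl 3-[(1S,2S)-7-(benzyloxy)-5-bromo-1-methyl-4-oxo-6-(propan-2-yl)-2-(prop-1-en-2-yl)-1,2,3,4-tetrahydronaphthalen-1-yl]propanoate | C=C(C)[C@@H]1CC(=O)c2c(Br)c(C(C)C)c(OCc3ccccc3)cc2[C@@]1(C)CCC(=O)OC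
F4 | step 1 | (2S,3R)-2-methyl-3-(prop-1-en-2-yl)cyclopentan-1-one | C=C(C)[C@@H]1CCC(=O)[C@H]1C
F5 | step 6 | 1-ethoxy-2-(propan-2-yl)-1,3-bis(trimethylsilyloxy)buta-1,3-diene (alkene geometry not defined) | CCOC(O[Si](C)(C)C)=C(C(C)C)C(=C)O[Si](C)(C)C
F6 | step 8 | methyl (4S,5S)-4-[4-(benzyloxy)-2-oxo-3-(propan-2-yl)-2H-pyran-6-yl]-4-methyl-7-oxo-5-(prop-1-en-2-yl)heptanoate | C=C(C)[C@H](CC=O)[C@](C)(CCC(=O)OC)C1=CC(OCc2ccccc2)=C(C(C)C)C(=O)O1
F7 | step 8 | methyl (4S,5S)-4-[4-(benzyloxy)-2-oxo-3-(propan-2-yl)-2H-pyran-6-yl]-7-hydroxy-9-methoxy-4-methyl-5-(prop-1-en-2-yl)non-8-ynoate (both epimers at C7) | C=C(C)[C@H](CC(O)C#COC)[C@](C)(CCC(=O)OC)C1=CC(OCc2ccccc2)=C(C(C)C)C(=O)O1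
F8 | step 10 | methyl 3-[(1S,2S)-7-(benzyloxy)-5-hydroxy-1-methyl-4-oxo-6-(propan-2-yl)-2-(prop-1-en-2-yl)-1,2,3,4-tetrahydronaphthalen-1-yl]propanoate | C=C(C)[C@@H]1CC(=O)c2c(O)c(C(C)C)c(OCc3ccccc3)cc2[C@@]1(C)CCC(=O)OC
F9 | step 10 | methyl 3-[(1S,2S)-7-(benzyloxy)-1-methyl-4,5,8-trioxo-6-(propan-2-yl)-2-(prop-1-en-2-yl)-1,2,3,4,5,8-hexahydronaphthalen-1-yl]propanoate | C=C(C)[C@@H]1CC(=O)C2=C(C(=O)C(OCc3ccccc3)=C(C(C)C)C2=O)[C@@]1(C)CCC(=O)OC
A1 | alternative 1 | (4R)-4-tert-butyl-2-[4,5,7-trimethoxy-6-(propan-2-yl)naphthalen-1-yl]-4,5-dihydro-1,3-oxazole | COc1ccc(C2=N[C@H](C(C)(C)C)CO2)c2cc(OC)c(C(C)C)c(OC)c12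
A2 | alternative 1 | isopropenyllithium | [Li]C(C)=C
A3 | alternative 1 | tert-butyl(3-iodopropoxy)dimethylsilane | ICCCO[Si](C)(C)C(C)(C)C
A4 | alternative 1 | (4R)-4-tert-butyl-2-[(1R,2S)-1-{3-[tert-butyl(dimethyl)silyl]oxypropyl}-4,5,7-trimethoxy-6-(propan-2-yl)-2-(prop-1-en-2-yl)-1,2-dihydronaphthalen-1-yl]-4,5-dihydro-1,3-oxazole | C=C(C)[C@@H]1C=C(OC)c2c(OC)c(C(C)C)c(OC)cc2[C@@]1(C3=N[C@H](C(C)(C)C)CO3)CCCO[Si](C)(C)C(C)(C)C
A5 | alternative 2 | (E)-2,4-dimethylpenta-2,4-dienal | C=C(C)/C=C(\C)C=O
A6 | alternative 2 | (E)-1-[tert-butyl(dimethyl)silyl]oxybuta-1,3-diene | C=C/C=C/O[Si](C)(C)C(C)(C)C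
A7 | alternative 2 | (1S,2R,6S)-2-[tert-butyl(dimethyl)silyl]oxy-1-methyl-6-(prop-1-en-2-yl)cyclohex-3-ene-1-carbaldehyde | C=C(C)[C@@H]1CC=C[C@@H](O[Si](C)(C)C(C)(C)C)[C@@]1(C)C=O
A8 | alternative 3 | 3-isopropoxy-4-isopropylcyclobut-3-ene-1,2-dione | CC(C)OC1=C(C(C)C)C(=O)C1=O
A9 | alternative 3 | C9-lithiated ring-B alkene: 7-lithio-8-methyl-9-(prop-1-en-2-yl)-8-{3-[tert-butyl(dimethyl)silyl]oxypropyl}-1,4-dioxaspiro[4.5]dec-6-ene, configuration as in the SMILES | C=C(C)[C@@H]1CC2(OCCO2)C=C([Li])[C@@]1(C)CCCO[Si](C)(C)C(C)(C)C
A10 | alternative 3 | 4-hydroxy-3-isopropoxy-2-isopropyl-4-(ring-B cyclohexenyl)cyclobut-2-en-1-one, the cyclohexenyl group being A9 without lithium; carbinol configuration not defined | C=C(C)[C@@H]1CC2(OCCO2)C=C(C3(O)C(OC(C)C)=C(C(C)C)C3=O)[C@@]1(C)CCCO[Si](C)(C)C(C)(C)C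
A11 | alternative 3 | ring-C hydroquinone: 5,8-dihydroxy-7-isopropoxy-6-isopropyl-1-methyl-2-(prop-1-en-2-yl)-1-{3-[tert-butyl(dimethyl)silyl]oxypropyl}tetralin with the C4 ketone as its ethylene ketal, configuration as in the SMILES | C=C(C)[C@@H]1CC2(OCCO2)c2c(O)c(C(C)C)c(OC(C)C)c(O)c2[C@@]1(C)CCCO[Si](C)(C)C(C)(C)C
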